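Numbering: heavy atoms in the order of the target SMILES, leaving out carbonyl O atoms and the CH2OH group: C1 (methyl), C2, C3, C4, O5, C6, C7, C8, C9 (C9′ = its CH2OH carbon), C10–C21, O22, C23, C24, N25, C26. Rings: A γ-lactone, B pyrrolidine, C piperidine, D cyclopentane, E cycloheptane, F cyclopentene, G δ-lactone.
Cuts, last-made first: ring G (C19–C18 and O22–C23 together, acrylic acid off a C18=C23 olefin); ring E (C17–C18, then C10–C11, ring F leaving as a C13-chiral cyclopentanone); ring A (C6–H/O5 closure, C4 from an allyl end, C2–C3); ring B (C2–C6); rings C/D (C7–C23, C9–C10, C8–C9).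
Forward: serine ester, allyl acrylate, chloroacetyl chloride and methyl 4-chloroacetoacetate give C/D in one flask, then B (Dieckmann), quaternary C2, A, alkylation with the ring F iodide, E, G, and removal of the helpers.
Stereochemistry: C9 from a chiral ammonium ion pair and C7 from the bridge; C2 from Pd/(R)-t-BuPHOX and C6 from the cis-fusion constraint of A/B; C13 from an (S)-BINOL aluminate; C10 from exo protonation; C18 and C23 from exo-face annulation.
Enabling feature: in the two-carbon bridge of the 2-azabicyclo[3.2.1]octene (rings C/D), C23 is a CH terminus beside the fully substituted C18, which is conjugated with C17=C16 of ring F. One-electron oxidation lets a carboxylate bind C23 and leaves an allyl radical at C18, placed for six-ring closure onto the acrylate CH2.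
Helpers: the C24 lactam carbonyl shields N25 from oxidation and activates C10; OTf at C16 blocks the second diene terminus and is later exchanged for H; TIPS protects O at C9′.

Key step: step 22

Remark on the chemistry: the sense of induction of two of the three chiral catalysts (steps 6, 13) is assigned by analogy with simple substrates. In each case the antipodal catalyst is equally available. For step 3, where both catalyst enantiomers are also available, the sense is to be established on the first run.

Step 1
Reactants: 1 L-serine methyl ester hydrochloride; 2 allyl acrylate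
Product: 3 methyl N-[3-(allyloxy)-3-oxopropyl]-L-serinate
Conditions: Et3N (1 equiv), MeCN, rt
Reagents that add atoms: none
Why: Aza-Michael addition of the primary amine to one equivalent of acrylate should stop at the secondary amine and brings in C26, C2 and the allyl ester; the serine stereocentre is erased in step 2.

Step 2
Reactants: 3 methyl N-[3-(allyloxy)-3-oxopropyl]-L-serinate; 4 chloroacetyl chloride
Product: 7 methyl 2-{(chloroacetyl)[3-(allyloxy)-3-oxopropyl]amino}acrylate, via N-chloroacetyl serinate 5 (not isolated), via O-mesylate 6 (not isolated)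
Conditions: 4, NaHCO3, CH2Cl2/H2O, 0 °C; dried organic layer, then MsCl, Et3N, CH2Cl2, 0 °C to rt
Reagents that add atoms: none
Why: Schotten–Baumann N-acylation followed by mesylation and E1cB β-elimination is the standard serine-to-dehydroalanine conversion and gives the Michael acceptor C8=C7 that already carries the C10–Cl electrophile.

Step 3
Reactants: 7 methyl 2-{(chloroacetyl)[3-(allyloxy)-3-oxopropyl]amino}acrylate; 8 methyl 4-chloroacetoacetate
Product: 11 dimethyl 2-[3-(allyloxy)-3-oxopropyl]-3,6-dioxo-2-azabicyclo[3.2.1]octane-1,5-dicarboxylate (rings C/D), via Michael adduct 9 (not isolated), via monocyclic lactam 10 (not isolated)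
Conditions: 4,4-dibutyl-2,6-bis(3,4,5-trifluorophenyl)-4,5-dihydro-3H-dinaphtho[2,1-c:1′,2′-e]azepinium bromide (5 mol %, whichever enantiomer gives the drawn configuration of 11), Cs2CO3, toluene, −20 °C, slow addition of 8; then NaI (cat.), DMF, 40 °C
Reagents that add atoms: none
Why: Three standard enolate reactions run in one flask: Michael addition of the β-keto ester to the dehydroalanine (C9–C8), asymmetric phase-transfer alkylation of the tertiary β-keto ester enolate by the tethered chloroacetamide (C9–C10, 6-exo-tet, C9 set by the chiral ion pair), and alkylation of the amino ester enolate by the α-chloro ketone (C7–C23, 5-exo-tet, C7 fixed because only the cis bridge can close).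

Step 4
Reactants: 11 bicyclic keto lactam diester
Product: 12 C18 tert-butyldimethylsilyl enol ether of 11 (C18=C23)
Conditions: TBSOTf, Et3N, CH2Cl2, 0 °C
Reagents that add atoms: tert-butyldimethylsilyl triflate, CC(C)(C)[Si](C)(C)OS(=O)(=O)C(F)(F)F
Why: Soft enolisation can only go towards C23 because C9 is quaternary, and the enol silane masks the acidic C23–H and the retro-Claisen-prone β-keto ester during steps 5 and 6.

Step 5
Reactants: 12 silyl enol ether
Product: 14 tricyclic C2-methyl C2-allyl ester C6 ketone (rings B/C/D; C2 epimers), via Dieckmann keto ester 13 (not isolated)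
Conditions: KOt-Bu, THF, −20 to 0 °C; then MeI, 0 °C to rt
Reagents that add atoms: iodomethane, CI
Why: Dieckmann condensation of the C2 ester enolate onto the C6 ester (5-exo-trig, as in the usual route to 4-oxopyrrolidine-3-carboxylates) closes ring B, and the stabilised enolate is C-methylated in the same flask; the C2 configuration is irrelevant here.

Step 6
Reactants: 14 allyl β-keto ester
Product: 15 C2-allyl C2-methyl C6 ketone (allyl on the face of C23, methyl on the face of C8)
Conditions: Pd2(dba)3 (5 mol %), (R)-4-tert-butyl-2-[2-(diphenylphosphanyl)phenyl]-4,5-dihydrooxazole ((R)-t-BuPHOX, 12 mol %), toluene, 30 °C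
Reagents that add atoms: none
Why: Decarboxylative asymmetric allylic alkylation (Tsuji type) passes through a palladium enolate in which the old C2 centre is erased, and because the two faces of ring B are sterically alike the ligand should decide the face of allylation.

Step 7
Reactants: 15 silyl enol ether ketone
Product: 16 C18 enol triflate
Conditions: CsF, PhNTf2, DME, rt
Reagents that add atoms: N-phenylbis(trifluoromethanesulfonimide), O=S(=O)(N(c1ccccc1)S(=O)(=O)C(F)(F)F)C(F)(F)F
Why: Fluoride cleavage of the enol silane gives the regiodefined enolate, which is O-sulfonylated (standard enol silane to enol triflate exchange); it comes after step 6 so that no enol triflate meets zerovalent palladium too early.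

Step 8
Reactants: 16 enol triflate keto ester
Product: 17 C9′ primary alcohol C6 carbinol (C6 epimers)
Conditions: LiBH4, THF, MeOH (1 equiv), 0 °C to rt
Reagents that add atoms: none
Why: Borohydride reduction with LiBH4 takes the C9′ ester and the C6 ketone but not the tertiary lactam or the enol triflate; the C6 configuration does not matter because it is re-oxidised in step 10.

Step 9
Reactants: 17 diol
Product: 18 C9′ triisopropylsilyl ether
Conditions: TIPSCl, imidazole, DMF, rt
Reagents that add atoms: chlorotriisopropylsilane, CC(C)[Si](Cl)(C(C)C)C(C)C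
Why: Silylation with a bulky chlorosilane should select the primary alcohol over the C6 carbinol, which lies between two quaternary carbons.

Step 10
Reactants: 18 silyl ether carbinol
Product: 19 C6 ketone
Conditions: DMP (1,1,1-triacetoxy-1,1-dihydro-1,2-benziodoxol-3(1H)-one), NaHCO3, CH2Cl2, rt
Reagents that add atoms: none
Why: Dess–Martin oxidation restores the non-enolisable C6 ketone under neutral conditions that leave the alkene, enol triflate and silyl ether untouched.

Step 11
Reactants: 19 allyl ketone
Product: 20 γ-keto acid (C2–CH2CO2H)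
Conditions: OsO4 (2 mol %), Oxone, DMF, rt
Reagents that add atoms: potassium peroxymonosulfate (Oxone), [K+].[O-]S(=O)(=O)OO
Why: Osmium-catalysed oxidative cleavage with peroxymonosulfate converts the monosubstituted alkene directly into the C4 acid, the electron-poor trisubstituted enol triflate being much slower.

Step 12
Reactants: 20 γ-keto acid
Product: 22 tetracyclic lactone lactam enol triflate (rings A/B/C/D), via hydroxylactone 21 (not isolated)
Conditions: Et3SiH, CF3CO2H/CH2Cl2, 0 °C to rt
Reagents that add atoms: none
Why: Ionic hydrogenation of a γ-keto acid: the quaternary C2 holds the acid as the cyclic hydroxylactone, acid ionises it to the acyloxocarbenium ion, and the silane can deliver hydride to C6 only on the methyl face, because the other face would give a trans-fused bicyclo[3.3.0] system.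

Step 13
Reactants: 23 cyclopent-2-enone; 24 dimethyl malonate
Product: 25 dimethyl 2-[(1S)-3-oxocyclopentyl]malonate
Conditions: LiAl[(S)-1,1′-binaphthalene-2,2′-diolate]2 (10 mol %), KOt-Bu (9 mol %), 4 Å molecular sieves, THF, rt
Reagents that add atoms: none
Why: Catalytic asymmetric Michael addition of a malonate to a cyclic enone with the bifunctional aluminium lithium binaphthoxide sets C13 by catalyst control.

Step 14
Reactants: 25 malonate adduct
Product: 26 methyl 2-[(1S)-3-oxocyclopentyl]acetate
Conditions: NaCl, H2O, DMSO, 150 °C
Reagents that add atoms: none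
Why: Krapcho decarboxylation removes one ester under neutral conditions and does not touch C13, which is β to the ketone.

Step 15
Reactants: 26 keto ester
Product: 27 methyl 2-[(7S)-1,4-dioxaspiro[4.4]nonan-7-yl]acetate
Conditions: ethylene glycol, p-TsOH (cat.), toluene, reflux, water separator
Reagents that add atoms: ethylene glycol, OCCO
Why: Acid-catalysed ketalisation protects the C16 ketone against hydride and amide bases.

Step 16
Reactants: 27 ketal ester
Product: 28 2-[(7R)-1,4-dioxaspiro[4.4]nonan-7-yl]ethanol
Conditions: LiAlH4, THF, 0 °C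
Reagents that add atoms: none
Why: Hydride reduction of the ester gives the C11 alcohol (the descriptor changes by priority only).

Step 17
Reactants: 28 alcohol
Product: 29 (7S)-7-(2-iodoethyl)-1,4-dioxaspiro[4.4]nonane
Conditions: I2, PPh3, imidazole, CH2Cl2, 0 °C
Reagents that add atoms: iodine, II
Why: Appel-type iodination converts the primary alcohol into the alkylating agent under conditions that spare the ketal.

Step 18
Reactants: 22 tetracyclic lactone lactam enol triflate; 29 (7S)-7-(2-iodoethyl)-1,4-dioxaspiro[4.4]nonane
Product: 31 C10-alkylated lactam (C11 endo and equatorial; H10 exo), via C10 epimer 30 (not isolated)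
Conditions: LDA (2.3 equiv), THF, −78 °C; 29, DMPU, −78 to −30 °C; LDA (1.3 equiv), −78 to −40 °C; AcOH, −78 °C
Reagents that add atoms: none
Why: Dianion alkylation: the lactone stays masked as its less reactive enolate while the amide enolate is alkylated axially from the exo face, then renewed deprotonation and kinetic protonation, again from the exo face syn to C8, should turn the chain to the endo side as the target requires.

Step 19
Reactants: 31 ketal
Product: 32 C16 ketone
Conditions: 1 M HCl, THF, rt
Reagents that add atoms: water, O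
Why: Mild acid hydrolysis of the dioxolane frees the cyclopentanone while lactone, lactam, enol triflate and the hindered TIPS ether remain.

Step 20
Reactants: 32 keto enol triflate
Product: 33 hexacyclic β,γ-unsaturated ketone (ring E closed; C17 epimers)
Conditions: Pd2(dba)3 (5 mol %), 2-dicyclohexylphosphanyl-2′,4′,6′-triisopropylbiphenyl (12 mol %), K3PO4, toluene, 80 °C
Reagents that add atoms: none
Why: Intramolecular palladium-catalysed α-alkenylation of a ketone enolate with an enol triflate forms C17–C18; of the two enolisable positions only C17 can reach C18 (seven-membered ring), and the weak base spares the lactone.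

Step 21
Reactants: 33 β,γ-unsaturated ketone
Product: 34 dienyl triflate C23=C18–C17=C16(OTf)
Conditions: KOt-Bu, THF, −40 to −10 °C; then PhNTf2
Reagents that add atoms: N-phenylbis(trifluoromethanesulfonimide), O=S(=O)(N(c1ccccc1)S(=O)(=O)C(F)(F)F)C(F)(F)F
Why: Enolate O-sulfonylation: reversible deprotonation removes the doubly activated C17–H (or C23–H of any conjugated tautomer) to give the linear dienolate, the thermodynamic one as with steroid enones, and this erases C17.

Step 22
Reactants: 34 dienyl triflate; 35 acrylic acid
Product: 36 heptacyclic bis-lactone lactam C16 enol triflate (ring G closed)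
Conditions: 35 (5 equiv), 3,6-di-tert-butyl-9-mesityl-10-phenylacridinium tetrafluoroborate (5 mol %), (PhS)2 (10 mol %), 2,6-lutidine (30 mol %), ClCH2CH2Cl, 450 nm LED, rt, N2
Reagents that add atoms: none
Why: Proposed new method: the photoexcited acridinium oxidises the 2-triflyloxy-1,3-diene C23=C18–C17=C16 of 34 to its radical cation, acrylate (from 35 and lutidine) binds the CH terminus C23 (O22–C23), the resulting C18–C17–C16 allyl radical adds through C18 to the acrylate CH2 (C19–C18), the α-acyl radical at C20 takes a hydrogen atom from PhSH, and PhS• re-oxidises the acridinyl radical, so that the step is redox-neutral and loses no atom. The closest known reaction type is the polar radical crossover cycloaddition of oxidisable alkenes with unsaturated acids under acridinium/thiol catalysis, known for 5-exo closure to γ-butyrolactones; the 6-endo closure with acrylic acid itself and a dienyl triflate as the alkene partner are not known. Ring G closes 6-endo-trig: attack on the unsubstituted β-carbon is polarity-matched (Giese type) and gives a stabilised α-acyl radical, whereas 5-exo attack on the α-carbon would give a primary radical and closure through C16 an eight-membered ring. C23 is set by attack of the carboxylate on the exo face of the azabicyclo[3.2.1]octene (syn to the C8 bridge; the endo face is covered by the N25–C24–C10 bridge and ring E), and C18 by ring E, which ties C17 to the endo side, so that C19 can only enter exo and cis to O22. The step needs chemoselective oxidation (secured by the C24 lactam, which takes N25 out of play, and by the absence of any other electron-rich π bond), regioselective O-attack (C16 is fully substituted and deactivated by OTf, C23 is a CH) and ring closure faster than hydrogen transfer to the allyl radical (low thiol loading and relief of the strain that the sp2 centre C18 causes in ring E). The C16=C17 enol triflate that remains stands exactly where the target has its alkene.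

Step 23
Reactants: 36 enol triflate
Product: 37 C16=C17 alkene
Conditions: Pd(OAc)2 (10 mol %), PPh3 (20 mol %), HCO2H, Et3N, DMF, 60 °C
Reagents that add atoms: none
Why: Palladium-catalysed formate reduction of an enol triflate (oxidative addition, formate exchange, decarboxylation, reductive elimination) replaces OTf by H without moving the double bond.

Step 24
Reactants: 37 lactam
Product: 38 tertiary amine (C24H2)
Conditions: Zn(OAc)2 (20 mol %), (EtO)3SiH, THF, 40 °C
Reagents that add atoms: none
Why: Zinc-catalysed hydrosilylation of tertiary amides reduces the lactam to the amine while esters and lactones are left, and C10 cannot be scrambled because ring E tolerates only one configuration.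

Step 25
Reactants: 38 silyl ether
Product: 39 target CNP0247797.1
Conditions: HF·pyridine, THF, 0 °C to rt; NaHCO3 work-up
Reagents that add atoms: none
Why: Fluoride-mediated desilylation under mildly acidic conditions frees the C9′ alcohol without opening either lactone.

Compound list
1 | L-serine methyl ester hydrochloride | COC(=O)[C@@H](N)CO.Cl | starting material
2 | allyl acrylate | C=CC(=O)OCC=C | starting material
3 | methyl N-[3-(allyloxy)-3-oxopropyl]-L-serinate | COC(=O)[C@H](CO)NCCC(=O)OCC=C | intermediate
4 | chloroacetyl chloride | ClCC(Cl)=O | starting material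
5 | methyl N-(chloroacetyl)-N-[3-(allyloxy)-3-oxopropyl]-L-serinate | COC(=O)[C@H](CO)N(CCC(=O)OCC=C)C(=O)CCl | intermediate
6 | O-mesylate of 5 | COC(=O)[C@H](COS(C)(=O)=O)N(CCC(=O)OCC=C)C(=O)CCl | intermediate
7 | methyl 2-{(chloroacetyl)[3-(allyloxy)-3-oxopropyl]amino}acrylate | C=C(C(=O)OC)N(CCC(=O)OCC=C)C(=O)CCl | intermediate
8 | methyl 4-chloroacetoacetate | COC(=O)CC(=O)CCl | starting material
9 | Michael adduct of 8 to 7 (labile centres C7, C9) | COC(=O)C(C(=O)CCl)CC(C(=O)OC)N(CCC(=O)OCC=C)C(=O)CCl | intermediate
10 | monocyclic δ-lactam, C9 quaternary as in 39, C7 labile | COC(=O)C1C[C@](C(=O)OC)(C(=O)CCl)CC(=O)N1CCC(=O)OCC=C | intermediate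
11 | dimethyl 2-[3-(allyloxy)-3-oxopropyl]-3,6-dioxo-2-azabicyclo[3.2.1]octane-1,5-dicarboxylate, C7 and C9 as in 39 | [C@@]12(C(=O)OC)C[C@@](C(=O)OC)(CC(=O)N1CCC(=O)OCC=C)C(=O)C2 | intermediate
12 | C18 TBS enol ether of 11 | [C@@]12(C(=O)OC)C[C@@](C(=O)OC)(CC(=O)N1CCC(=O)OCC=C)C(O[Si](C)(C)C(C)(C)C)=C2 | intermediate
13 | Dieckmann β-keto allyl ester, ring B closed, C2–H | [C@]123C[C@@](C(=O)OC)(CC(=O)N1CC(C(=O)OCC=C)C2=O)C(O[Si](C)(C)C(C)(C)C)=C3 | intermediate
14 | C2-methyl β-keto allyl ester (C2 epimers) | [C@]123C[C@@](C(=O)OC)(CC(=O)N1CC(C)(C(=O)OCC=C)C2=O)C(O[Si](C)(C)C(C)(C)C)=C3 | intermediate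
15 | C2-allyl C2-methyl C6 ketone, C2 as in 39 | [C@]123C[C@@](C(=O)OC)(CC(=O)N1C[C@](C)(CC=C)C2=O)C(O[Si](C)(C)C(C)(C)C)=C3 | intermediate
16 | C18 enol triflate of the 15 series | [C@]123C[C@@](C(=O)OC)(CC(=O)N1C[C@](C)(CC=C)C2=O)C(OS(=O)(=O)C(F)(F)F)=C3 | intermediate
17 | C9′ alcohol, C6 carbinol (C6 epimers) | [C@]123C[C@@](CO)(CC(=O)N1C[C@](C)(CC=C)C2O)C(OS(=O)(=O)C(F)(F)F)=C3 | intermediate
18 | C9′ TIPS ether of 17 | [C@]123C[C@@](CO[Si](C(C)C)(C(C)C)C(C)C)(CC(=O)N1C[C@](C)(CC=C)C2O)C(OS(=O)(=O)C(F)(F)F)=C3 | intermediate
19 | C6 ketone, C9′ TIPS ether | [C@]123C[C@@](CO[Si](C(C)C)(C(C)C)C(C)C)(CC(=O)N1C[C@](C)(CC=C)C2=O)C(OS(=O)(=O)C(F)(F)F)=C3 | intermediate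
20 | γ-keto acid | [C@]123C[C@@](CO[Si](C(C)C)(C(C)C)C(C)C)(CC(=O)N1C[C@](C)(CC(=O)O)C2=O)C(OS(=O)(=O)C(F)(F)F)=C3 | intermediate
21 | cyclic hydroxylactone (pseudo acid) of 20, OH on the methyl face | [C@]123C[C@@](CO[Si](C(C)C)(C(C)C)C(C)C)(CC(=O)N1C[C@]4(C)CC(=O)O[C@]24O)C(OS(=O)(=O)C(F)(F)F)=C3 | intermediate
22 | tetracyclic γ-lactone lactam enol triflate, C2, C6, C7, C9 as in 39 | [C@]123C[C@@](CO[Si](C(C)C)(C(C)C)C(C)C)(CC(=O)N1C[C@]4(C)CC(=O)O[C@H]24)C(OS(=O)(=O)C(F)(F)F)=C3 | intermediate
23 | cyclopent-2-enone | O=C1C=CCC1 | starting material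
24 | dimethyl malonate | COC(=O)CC(=O)OC | starting material
25 | dimethyl 2-[(1S)-3-oxocyclopentyl]malonate | COC(=O)C(C(=O)OC)[C@H]1CCC(=O)C1 | intermediate
26 | methyl 2-[(1S)-3-oxocyclopentyl]acetate | COC(=O)C[C@H]1CCC(=O)C1 | intermediate
27 | methyl 2-[(7S)-1,4-dioxaspiro[4.4]nonan-7-yl]acetate | COC(=O)C[C@H]1CCC2(C1)OCCO2 | intermediate
28 | 2-[(7R)-1,4-dioxaspiro[4.4]nonan-7-yl]ethanol | OCC[C@H]1CCC2(C1)OCCO2 | intermediate
29 | (7S)-7-(2-iodoethyl)-1,4-dioxaspiro[4.4]nonane | ICC[C@H]1CCC2(C1)OCCO2 | intermediate
30 | C10-alkylated lactam, chain exo (C10 epimer of 31) | [C@]123C[C@@](CO[Si](C(C)C)(C(C)C)C(C)C)([C@@H](CC[C@H]4CCC5(C4)OCCO5)C(=O)N1C[C@]6(C)CC(=O)O[C@H]26)C(OS(=O)(=O)C(F)(F)F)=C3 | intermediate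
31 | C10-alkylated lactam, chain endo, C10 and C13 as in 39 | [C@]123C[C@@](CO[Si](C(C)C)(C(C)C)C(C)C)([C@H](CC[C@H]4CCC5(C4)OCCO5)C(=O)N1C[C@]6(C)CC(=O)O[C@H]26)C(OS(=O)(=O)C(F)(F)F)=C3 | intermediate
32 | C16 ketone from 31 | [C@]123C[C@@](CO[Si](C(C)C)(C(C)C)C(C)C)([C@H](CC[C@H]4CCC(=O)C4)C(=O)N1C[C@]5(C)CC(=O)O[C@H]25)C(OS(=O)(=O)C(F)(F)F)=C3 | intermediate
33 | hexacyclic β,γ-unsaturated C16 ketone, ring E closed (C17 epimers) | [C@]123C[C@@]4(CO[Si](C(C)C)(C(C)C)C(C)C)[C@H](CC[C@H]5CCC(=O)C5C4=C3)C(=O)N1C[C@]6(C)CC(=O)O[C@H]26 | intermediate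
34 | hexacyclic dienyl triflate C23=C18–C17=C16(OTf) | [C@]123C[C@@]4(CO[Si](C(C)C)(C(C)C)C(C)C)[C@H](CC[C@H]5CCC(OS(=O)(=O)C(F)(F)F)=C5C4=C3)C(=O)N1C[C@]6(C)CC(=O)O[C@H]26 | intermediate
35 | acrylic acid | C=CC(=O)O | starting material
36 | heptacyclic bis-lactone lactam C16 enol triflate, all eight stereocentres as in 39 | [C@]123C[C@@]4(CO[Si](C(C)C)(C(C)C)C(C)C)[C@H](CC[C@H]5CCC(OS(=O)(=O)C(F)(F)F)=C5[C@]47CCC(=O)O[C@H]37)C(=O)N1C[C@]6(C)CC(=O)O[C@H]26 | intermediate
37 | heptacyclic bis-lactone lactam with C16=C17 alkene | [C@]123C[C@@]4(CO[Si](C(C)C)(C(C)C)C(C)C)[C@H](CC[C@H]5CCC=C5[C@]47CCC(=O)O[C@H]37)C(=O)N1C[C@]6(C)CC(=O)O[C@H]26 | intermediate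
38 | O-TIPS ether of the target | [C@]123C[C@@]4(CO[Si](C(C)C)(C(C)C)C(C)C)[C@H](CC[C@H]5CCC=C5[C@]47CCC(=O)O[C@H]37)CN1C[C@]6(C)CC(=O)O[C@H]26 | intermediate
39 | CNP0247797.1 | C[C@@]12CC(=O)O[C@@H]1[C@]13C[C@@]4(CO)[C@H](CC[C@H]5CCC=C5[C@]45CCC(=O)O[C@H]15)CN3C2 | target

Total steps: 25. Longest linear sequence: 20 (steps 1–12 and 18–25). Steps 13–17 form the side branch.

Steps most likely to fail

1. Step 22 (Proposed new method).
- What may go wrong: hydrogen transfer to the stabilised allyl radical before ring closure; slow closure because the ester must reach the s-cis geometry; radical polymerisation or thiol addition consuming acrylic acid; deprotonation of the radical cation instead of carboxylate capture.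
- Fallback with known chemistry, from 34: dimethyldioxirane should epoxidise the C18=C23 bond, the electron-richer double bond, which is open on its exo face, to give the vinyl epoxide F1. Cp2TiCl (trivalent titanium, made from Cp2TiCl2 and Zn) with collidine hydrochloride opens it reductively (Nugent–RajanBabu opening) to the C18 allyl radical carrying the C23–O–Ti group. Methyl acrylate traps this radical from the exo face (Giese addition) to give the δ-hydroxy ester F2. Acid-catalysed lactonisation of F2 returns to the route at 36.

2. Step 3.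
- What may go wrong: self-condensation of 8; poor facial discrimination in the ion pair during the C9–C10 alkylation; stalling of the last closure because the chloro ketone rests as its own enolate.
- Fallback, from 7 and 8: the cascade is run with achiral Bu4NBr through the racemic monocyclic lactam F3 to the racemic bicycle F4. Kinetic resolution by asymmetric transfer hydrogenation with RuCl(p-cymene)[TsDPEN] (ligand enantiomer as required to spare 11) and HCO2H/Et3N reduces the C18 ketone of the unwanted enantiomer to the carbinol F5. The unreacted enantiomer is 11, which re-enters at step 4.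

3. Step 20.
- What may go wrong: slow oxidative addition at the enol triflate next to quaternary C9; reluctant reductive elimination from the palladacycle that leads to the seven-membered ring; hydrolysis of the triflate; base-induced damage to the lactone.
- Fallback, from 32: TMSOTf/Et3N converts the ketone into its enol silanes, of which the C16=C17 isomer is the trimethylsilyl enol ether F6. With Bu3SnF and Pd2(dba)3/P(t-Bu)3 in toluene, the tin enolate formed in situ couples with the enol triflate without any added base to give 33. The C15=C16 isomer cannot reach C18 and is hydrolysed back to 32.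

Further compounds
F1 | step 22 | exo C18–C23 epoxide of 34 (vinyl epoxide) | [C@]123C[C@@]4(CO[Si](C(C)C)(C(C)C)C(C)C)[C@H](CC[C@H]5CCC(OS(=O)(=O)C(F)(F)F)=C5[C@]47O[C@H]37)C(=O)N1C[C@]6(C)CC(=O)O[C@H]26
F2 | step 22 | C23 exo alcohol with C18 exo CH2CH2CO2Me chain (δ-hydroxy ester) | [C@]123C[C@@]4(CO[Si](C(C)C)(C(C)C)C(C)C)[C@H](CC[C@H]5CCC(OS(=O)(=O)C(F)(F)F)=C5[C@@]4(CCC(=O)OC)[C@@H]3O)C(=O)N1C[C@]6(C)CC(=O)O[C@H]26
F3 | step 3 | racemic monocyclic δ-lactam (racemic 10) | COC(=O)C1CC(C(=O)OC)(C(=O)CCl)CC(=O)N1CCC(=O)OCC=C
F4 | step 3 | racemic bicyclic keto lactam diester (racemic 11) | COC(=O)C12CC(C(=O)OC)(CC(=O)N1CCC(=O)OCC=C)C(=O)C2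
F5 | step 3 | C18 carbinol of the enantiomer of 11 | [C@]12(C(=O)OC)C[C@](C(=O)OC)(CC(=O)N1CCC(=O)OCC=C)C(O)C2
F6 | step 20 | C16=C17 trimethylsilyl enol ether of 32 | [C@]123C[C@@](CO[Si](C(C)C)(C(C)C)C(C)C)([C@H](CC[C@H]4CCC(O[Si](C)(C)C)=C4)C(=O)N1C[C@]5(C)CC(=O)O[C@H]25)C(OS(=O)(=O)C(F)(F)F)=C3
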